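**Strategy.** Everything rests on the C3a–C3 bond of the dihydrofuran ring, the bond from the arene carbon ortho to O1 to the benzylic carbinol carbon C3. C3 is a secondary carbinol next to the C2 stereocentre, so it is taken from an aldehyde, and C3a from an aryl iodide; the two electrophilic carbons are joined reductively by an intramolecular Ni/Cr (Nozaki–Hiyama–Kishi) coupling. One operation closes the O1–C2–C3–C3a–C7a ring and sets C3 trans to the C2 isopropenyl group. The precursor is (2R)-2-(4-acetyl-2-iodophenoxy)-3-methylbut-3-enal, whose C2 comes from L-glyceraldehyde acetonide. Ketone reduction, double tigloylation and allylic oxidation of the isopropenyl methyl finish the route.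

Key step: step 4

Assumption: (S)-2,2-dimethyl-1,3-dioxolane-4-carbaldehyde and 1-(4-fluoro-3-iodophenyl)ethan-1-one are taken as catalogue compounds; the aldehyde is used freshly distilled because it oligomerises on storage.

Step 1
Reactants: 1 (S)-2,2-dimethyl-1,3-dioxolane-4-carbaldehyde; 2 isopropenylmagnesium bromide
Product: 3 (1R)-1-[(4S)-2,2-dimethyl-1,3-dioxolan-4-yl]-2-methylprop-2-en-1-ol
Conditions: THF, −78 °C → −40 °C; aq. NH4Cl
Reagents that add atoms: none
Why: Grignard 1,2-addition to an α,β-dialkoxy aldehyde, in which attack anti to the C4–O bond (Felkin–Anh/Cornforth) should make the anti (1R,4S) adduct the major isomer; the minor syn epimer is removed by chromatography, and C4 serves only as a control centre that step 3 excises.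

Step 2
Reactants: 3 (1R)-1-[(4S)-2,2-dimethyl-1,3-dioxolan-4-yl]-2-methylprop-2-en-1-ol; 4 1-(4-fluoro-3-iodophenyl)ethan-1-one
Product: 5 (1R)-1-[(4S)-2,2-dimethyl-1,3-dioxolan-4-yl]-2-methylprop-2-en-1-yl 4-acetyl-2-iodophenyl ether
Conditions: KHMDS, THF, −20 °C; then 4, DMF, 0 °C → rt
Reagents that add atoms: none
Why: SNAr (addition–elimination) of the potassium alkoxide at the fluoride para to the acetyl group; the carbinol C–O bond is not touched, so the carbinol centre keeps its configuration, and the iodide is not displaced.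

Step 3
Reactants: 5 (1R)-1-[(4S)-2,2-dimethyl-1,3-dioxolan-4-yl]-2-methylprop-2-en-1-yl 4-acetyl-2-iodophenyl ether
Product: 6 (2R)-2-(4-acetyl-2-iodophenoxy)-3-methylbut-3-enal
Conditions: H5IO6, EtOAc, rt; crude aldehyde used at once
Reagents that add atoms: none
Why: Periodic acid hydrolyses the terminal isopropylidene acetal and cleaves the freed 1,2-diol in the same pot (Malaprade glycol cleavage), which removes the control centre as formaldehyde and unveils the C3 aldehyde without base, so the α-aryloxy centre should not enolise.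

Step 4
Reactants: 6 (2R)-2-(4-acetyl-2-iodophenoxy)-3-methylbut-3-enal
Product: 8 (2R,3S)-5-acetyl-2-(prop-1-en-2-yl)-2,3-dihydro-1-benzofuran-3-ol, via arylchromium(III) dichloride 7 (not isolated)
Conditions: CrCl2 (6 equiv), NiCl2 (1 mol%), degassed DMF (0.02 M), rt; aqueous work-up
Reagents that add atoms: none
Why: Ni(0), generated from NiCl2 by Cr(II), inserts into the C3a–I bond, the aryl group is passed to Cr(III) to give arylchromium 7, and this adds intramolecularly to the C3 aldehyde through a Cr–O-bound transition state to give a Cr(III) alkoxide that is hydrolysed on work-up. The closest known reaction type is the intramolecular Nozaki–Hiyama–Kishi coupling of an aryl iodide with an aldehyde, a reductive union of two electrophilic carbons. The dihydrofuran ring O1–C2–C3–C3a–C7a is closed in the 5-exo-trig mode. The new C3 stereocentre is controlled by C2 (1,2-induction): in the nearly planar forming ring the chromium-bound carbonyl oxygen turns to the face opposite the C2 isopropenyl group, so that only the aldehyde hydrogen passes that group, which should give the 2,3-trans (2R,3S) alcohol. The step needs chemoselectivity for the aldehyde over the aryl methyl ketone and over Heck-type 5-exo insertion into the isopropenyl alkene, secured by the aldehyde-specific arylchromium(III) and by keeping nickel at about 1 mol%; the neutral, aprotic medium should preserve the enolisable C2 centre.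

Step 5
Reactants: 8 (2R,3S)-5-acetyl-2-(prop-1-en-2-yl)-2,3-dihydro-1-benzofuran-3-ol
Product: 9 (2R,3S)-5-[(1R)-1-hydroxyethyl]-2-(prop-1-en-2-yl)-2,3-dihydro-1-benzofuran-3-ol
Conditions: RuCl[(R,R)-TsDPEN](p-cymene) (1 mol%), HCO2H/Et3N (5:2), DMF, 30 °C
Reagents that add atoms: none
Why: Noyori asymmetric transfer hydrogenation of the aryl methyl ketone, in which the (R,R)-TsDPEN–Ru hydride sets the (R)-carbinol by reagent control as for acetophenone; formate makes the reduction irreversible while the alkene, the allyl aryl ether and the C3 alcohol stay untouched.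

Step 6
Reactants: 9 (2R,3S)-5-[(1R)-1-hydroxyethyl]-2-(prop-1-en-2-yl)-2,3-dihydro-1-benzofuran-3-ol; 10 tiglic acid (3 equiv)
Product: 11 (1R)-1-[(2R,3S)-2-(prop-1-en-2-yl)-3-{[(2E)-2-methylbut-2-enoyl]oxy}-2,3-dihydro-1-benzofuran-5-yl]ethyl (2E)-2-methylbut-2-enoate
Conditions: DCC, DMAP, CH2Cl2, 0 °C → rt
Reagents that add atoms: none
Why: Steglich esterification of both secondary alcohols; only O–acyl bonds form, so no stereocentre is touched and the (E)-geometry of the tigloyl groups is kept.

Step 7
Reactants: 11 (1R)-1-[(2R,3S)-2-(prop-1-en-2-yl)-3-{[(2E)-2-methylbut-2-enoyl]oxy}-2,3-dihydro-1-benzofuran-5-yl]ethyl (2E)-2-methylbut-2-enoate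
Product: 12 (1R)-1-[(2R,3S)-2-(3-oxoprop-1-en-2-yl)-3-{[(2E)-2-methylbut-2-enoyl]oxy}-2,3-dihydro-1-benzofuran-5-yl]ethyl (2E)-2-methylbut-2-enoate (CNP0292799.1)
Conditions: SeO2 (1.5 equiv), 1,4-dioxane, 70 °C
Reagents that add atoms: selenium dioxide O=[Se]=O
Why: Riley allylic oxidation (ene reaction, then [2,3]-sigmatropic shift) at the methyl group of the electron-rich 1,1-disubstituted alkene, which SeO2 prefers over the allylic methine C2–H and over the electron-poor tiglate alkenes, to give the 2-substituted acrolein.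

**Compound list**

1 | (S)-2,2-dimethyl-1,3-dioxolane-4-carbaldehyde (2,3-O-isopropylidene-L-glyceraldehyde) | O=C[C@@H]1COC(C)(C)O1 | starting material
2 | isopropenylmagnesium bromide (prop-1-en-2-ylmagnesium bromide) | C=C(C)[Mg]Br | starting material
3 | (1R)-1-[(4S)-2,2-dimethyl-1,3-dioxolan-4-yl]-2-methylprop-2-en-1-ol | C=C(C)[C@H]([C@@H]1COC(C)(C)O1)O | intermediate
4 | 1-(4-fluoro-3-iodophenyl)ethan-1-one | CC(=O)c1ccc(F)c(I)c1 | starting material
5 | (1R)-1-[(4S)-2,2-dimethyl-1,3-dioxolan-4-yl]-2-methylprop-2-en-1-yl 4-acetyl-2-iodophenyl ether | C=C(C)[C@H]([C@@H]1COC(C)(C)O1)Oc1ccc(C(C)=O)cc1I | intermediate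
6 | (2R)-2-(4-acetyl-2-iodophenoxy)-3-methylbut-3-enal | C=C(C)[C@H](C=O)Oc1ccc(C(C)=O)cc1I | intermediate
7 | arylchromium(III) dichloride derived from 6 | C=C(C)[C@H](C=O)Oc1ccc(C(C)=O)cc1[Cr](Cl)Cl | intermediate
8 | (2R,3S)-5-acetyl-2-(prop-1-en-2-yl)-2,3-dihydro-1-benzofuran-3-ol | C=C(C)[C@H]1Oc2ccc(C(C)=O)cc2[C@@H]1O | intermediate
9 | (2R,3S)-5-[(1R)-1-hydroxyethyl]-2-(prop-1-en-2-yl)-2,3-dihydro-1-benzofuran-3-ol | C=C(C)[C@H]1Oc2ccc([C@@H](C)O)cc2[C@@H]1O | intermediate
10 | tiglic acid, (2E)-2-methylbut-2-enoic acid | C/C=C(\C)C(=O)O | starting material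
11 | (1R)-1-[(2R,3S)-2-(prop-1-en-2-yl)-3-{[(2E)-2-methylbut-2-enoyl]oxy}-2,3-dihydro-1-benzofuran-5-yl]ethyl (2E)-2-methylbut-2-enoate | C=C(C)[C@H]1Oc2ccc([C@@H](C)OC(=O)/C(C)=C/C)cc2[C@@H]1OC(=O)/C(C)=C/C | intermediate
12 | (1R)-1-[(2R,3S)-2-(3-oxoprop-1-en-2-yl)-3-{[(2E)-2-methylbut-2-enoyl]oxy}-2,3-dihydro-1-benzofuran-5-yl]ethyl (2E)-2-methylbut-2-enoate | C=C(C=O)[C@H]1Oc2ccc([C@@H](C)OC(=O)/C(C)=C/C)cc2[C@@H]1OC(=O)/C(C)=C/C | target

**Step count.** Total: 7 steps. Longest linear sequence: 7 steps (1 → 12).

**Steps most likely to fail**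

Step 4. The ring closure may show too little 1,2-induction, so that cis and trans closure compete, and the α-aryloxy aldehyde may lose part of its C2 configuration by enolisation before it cyclises. The fallback sets out from 6 and comes back at 11. It accepts the closure as it comes and corrects C3 afterwards. The cis alcohol (2R,3R)-5-acetyl-2-(prop-1-en-2-yl)-2,3-dihydro-1-benzofuran-3-ol F1 is separated and esterified with tiglic acid 10 under Mitsunobu conditions (PPh3, DIAD, THF, 0 °C). This should invert C3 and give the trans 3-tiglate ketone F2. The same transfer hydrogenation as in step 5 should then give the (R)-carbinol F3, and Steglich esterification with 10 rejoins the route at 11.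

Step 7. The ene reaction may also engage the allylic C2–H, the oxidation may stall at the alcohol level or run on, and hot selenous acid may ionise the electron-rich benzylic tiglates. The fallback sets out from 11 and comes back at 12. The oxidation is split into two mild stages. Catalytic SeO2 with tert-butyl hydroperoxide in CH2Cl2 at room temperature should stop at the allylic alcohol F4. Activated MnO2 in CH2Cl2 then oxidises this primary allylic alcohol chemoselectively to 12.

Step 1. Facial discrimination in the Grignard addition may be low, so that much material ends as the syn epimer and the separation becomes wasteful. The fallback sets out from 1 (with 2) and comes back at 3. The unseparated mixture of 3 and its syn epimer F5 is oxidised with Dess–Martin periodinane to the enone F6. Zn(BH4)2 in Et2O at −30 °C then reduces the zinc chelate of the carbonyl and the ring oxygen O3 from the face away from C5, which should give the anti alcohol 3 from both epimers.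

Further compounds
F1 | step 4 | (2R,3R)-5-acetyl-2-(prop-1-en-2-yl)-2,3-dihydro-1-benzofuran-3-ol | C=C(C)[C@H]1Oc2ccc(C(C)=O)cc2[C@H]1O
F2 | step 4 | (2R,3S)-5-acetyl-2-(prop-1-en-2-yl)-2,3-dihydro-1-benzofuran-3-yl (2E)-2-methylbut-2-enoate | C=C(C)[C@H]1Oc2ccc(C(C)=O)cc2[C@@H]1OC(=O)/C(C)=C/C
F3 | step 4 | (2R,3S)-5-[(1R)-1-hydroxyethyl]-2-(prop-1-en-2-yl)-2,3-dihydro-1-benzofuran-3-yl (2E)-2-methylbut-2-enoate | C=C(C)[C@H]1Oc2ccc([C@@H](C)O)cc2[C@@H]1OC(=O)/C(C)=C/C
F4 | step 7 | (1R)-1-[(2R,3S)-2-(3-hydroxyprop-1-en-2-yl)-3-{[(2E)-2-methylbut-2-enoyl]oxy}-2,3-dihydro-1-benzofuran-5-yl]ethyl (2E)-2-methylbut-2-enoate | C=C(CO)[C@H]1Oc2ccc([C@@H](C)OC(=O)/C(C)=C/C)cc2[C@@H]1OC(=O)/C(C)=C/C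
F5 | step 1 | (1S)-1-[(4S)-2,2-dimethyl-1,3-dioxolan-4-yl]-2-methylprop-2-en-1-ol | C=C(C)[C@@H]([C@@H]1COC(C)(C)O1)O
F6 | step 1 | 1-[(4S)-2,2-dimethyl-1,3-dioxolan-4-yl]-2-methylprop-2-en-1-one | C=C(C)C(=O)[C@@H]1COC(C)(C)O1
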